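Ring B is cut back to a γ-lactone: C7a is the lactone carbonyl and C7 a one-carbon unit added last. That leaves ring A as an oxolan-2-one in which C3 (aryl) and C3a (allyl) sit β and α to C7a, so both bonds are made in one flask by aryl cuprate addition to a butenolide and allylation of the enolate, the C2 methyl relaying configuration to C3 and C3 to C3a. The butenolide already carries C4–C6 as a 2-methoxypropanoate whose C5 centre is fixed beforehand as a single (S) epimer by auxiliary-controlled alkylation. Ring B is then closed by methoxymethyl addition to C7a, Claisen condensation and cyclodehydration.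

Key step: step 7

Remark: atoms are numbered as in the target benzofuranone (O1, C2 methyl, C3 aryl, C3a allyl, C4, C5 methoxy, C6 carbonyl, C7 methoxy, C7a); the target is read as (2R,3S,3aR,5S); Ar = 3,4,5-trimethoxyphenyl.

Step 1
Reactants: 1 (4R)-4-benzyl-1,3-oxazolidin-2-one; 2 methoxyacetyl chloride
Product: 4 (4R)-4-benzyl-3-(methoxyacetyl)-1,3-oxazolidin-2-one, via N-lithio oxazolidinone 3 (not isolated)
Conditions: n-BuLi, THF, −78 °C; then 2, −78 to 0 °C
Reagents that add atoms: none
Why: N-acylation of the lithiated oxazolidinone by an acid chloride is the standard loading of an Evans auxiliary; no stereocentre is formed and the benzyl-bearing centre is not touched.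

Step 2
Reactants: 4 (4R)-4-benzyl-3-(methoxyacetyl)-1,3-oxazolidin-2-one; 5 tert-butyl 2-(bromomethyl)prop-2-enoate
Product: 7 tert-butyl (4S)-5-[(4R)-4-benzyl-2-oxo-1,3-oxazolidin-3-yl]-4-methoxy-2-methylidene-5-oxopentanoate, via sodium Z-enolate 6 (not isolated)
Conditions: NaN(SiMe3)2, THF, −78 °C; then 5, −78 to −45 °C
Reagents that add atoms: none
Why: Evans-type asymmetric alkylation of the chelated sodium (Z)-enolate of a glycolate imide by a very reactive allylic bromide (SN2 or SN2' displacement, same product), the electrophile entering on the enolate face opposite the benzyl group of the (R)-auxiliary, which should set C5 as (S).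

Step 3
Reactants: 7 tert-butyl (4S)-5-[(4R)-4-benzyl-2-oxo-1,3-oxazolidin-3-yl]-4-methoxy-2-methylidene-5-oxopentanoate
Product: 8 5-tert-butyl 1-methyl (2S)-2-methoxy-4-methylidenepentanedioate
Conditions: MeMgBr, MeOH, CH2Cl2, 0 °C
Reagents that add atoms: methanol, CO (delivered as methoxymagnesium bromide, CO[Mg]Br, made in the flask from MeMgBr and MeOH)
Why: magnesium methoxide transesterification attacks the exocyclic imide carbonyl selectively and is mild enough to leave the α-methoxy centre and the tert-butyl acrylate alone, so C5 should pass unchanged while the auxiliary is released for recovery.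

Step 4
Reactants: 8 5-tert-butyl 1-methyl (2S)-2-methoxy-4-methylidenepentanedioate
Product: 9 (4S)-4,5-dimethoxy-2-methylidene-5-oxopentanoic acid
Conditions: CF3CO2H, CH2Cl2, 0 °C to rt
Reagents that add atoms: none
Why: acidolysis of a tert-butyl ester (loss of 2-methylpropene through the tert-butyl cation) should free only the acrylic acid, since the methyl ester, the methyl ether and C5 are inert to the acid.

Step 5
Reactants: 9 (4S)-4,5-dimethoxy-2-methylidene-5-oxopentanoic acid; 10 (2R)-but-3-en-2-ol
Product: 11 5-[(2R)-but-3-en-2-yl] 1-methyl (2S)-2-methoxy-4-methylidenepentanedioate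
Conditions: DCC, DMAP (cat.), CH2Cl2, 0 °C to rt
Reagents that add atoms: none
Why: Steglich esterification activates the acid and not the alcohol, so the carbinol C–O bond of 10 stays intact and its (R) configuration is carried over as the future C2.

Step 6
Reactants: 11 5-[(2R)-but-3-en-2-yl] 1-methyl (2S)-2-methoxy-4-methylidenepentanedioate
Product: 12 methyl (2S)-2-methoxy-3-[(5R)-5-methyl-2-oxo-2,5-dihydrofuran-3-yl]propanoate
Conditions: second-generation Grubbs catalyst RuCl2(=CHPh)(PCy3)(H2IMes) (5 mol%), CH2Cl2, 40 °C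
Reagents that add atoms: none
Why: ring-closing metathesis of an allylic ester of a 2-substituted acrylic acid is an established entry to α-substituted butenolides, the catalyst loading on the monosubstituted alkene and closing onto the acrylate with loss of ethene, with no stereocentre involved.

Step 7
Reactants: 12 methyl (2S)-2-methoxy-3-[(5R)-5-methyl-2-oxo-2,5-dihydrofuran-3-yl]propanoate; 13 5-bromo-1,2,3-trimethoxybenzene; 14 allyl bromide
Product: 18 methyl (2S)-2-methoxy-3-[(3R,4S,5R)-5-methyl-2-oxo-3-(prop-2-en-1-yl)-4-(3,4,5-trimethoxyphenyl)oxolan-3-yl]propanoate, via aryllithium 15 (not isolated), via lithium diarylcuprate 16 (not isolated), via lithium lactone enolate 17 (not isolated)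
Conditions: 13, t-BuLi (2 equiv per bromide), Et2O, −78 °C; CuBr·SMe2 (0.5 equiv per aryllithium), −78 to −40 °C; then 12, Et2O/THF, −78 to −40 °C; then 14 (excess), DMPU, THF, −78 to −40 °C
Reagents that add atoms: none
Why: The Gilman reagent 16 forms a π-complex with the s-trans enoate, transfers one aryl group to the β-carbon through a trivalent copper intermediate and reductive elimination, and leaves the lithium enolate 17, which displaces bromide from 14 in an SN2 C-allylation; no ring is closed. This is the tandem cuprate conjugate addition–enolate alkylation known for γ-substituted butenolides, in which each bond forms anti to the neighbouring ring substituent. C3 (lactone C4) is set by aryl delivery to the face opposite the C2 methyl group, and C3a (lactone C3) by approach of allyl bromide opposite the new aryl group, which leaves the C4–C6 chain cis to aryl as the target requires. The step needs 1,4- over 1,2-addition and attack on the enoate and not on the side-chain ester, which the soft cuprate (no free aryllithium) and the reactive cyclic enoate should secure, and C- over O-allylation, which the lithium counter-ion and the soft allylic halide should secure. The one acidic spectator, H–C5 of the α-methoxy ester, is guarded by keeping 17 at or below −40 °C and trapping it at once with excess 14 and DMPU, so that alkylation should outrun proton transfer.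

Step 8
Reactants: 18 methyl (2S)-2-methoxy-3-[(3R,4S,5R)-5-methyl-2-oxo-3-(prop-2-en-1-yl)-4-(3,4,5-trimethoxyphenyl)oxolan-3-yl]propanoate
Product: 19 (2S)-2-methoxy-3-[(3R,4S,5R)-5-methyl-2-oxo-3-(prop-2-en-1-yl)-4-(3,4,5-trimethoxyphenyl)oxolan-3-yl]propanoic acid
Conditions: LiOH·H2O, THF/H2O, 0 °C; then aq. HCl to pH 2
Reagents that add atoms: lithium hydroxide, [Li+].[OH-]
Why: saponification of the unhindered, α-alkoxy-activated methyl ester should be far faster than attack on the neopentyl lactone, any opened lactone re-closes on acidification, and brief cold hydroxide should not epimerise C5.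

Step 9
Reactants: 19 (2S)-2-methoxy-3-[(3R,4S,5R)-5-methyl-2-oxo-3-(prop-2-en-1-yl)-4-(3,4,5-trimethoxyphenyl)oxolan-3-yl]propanoic acid
Product: 21 methyl (2S)-3-[(3R,4S,5R)-2-hydroxy-2-(methoxymethyl)-5-methyl-3-(prop-2-en-1-yl)-4-(3,4,5-trimethoxyphenyl)oxolan-3-yl]-2-methoxypropanoate (anomers), via lactol acid 20 (not isolated)
Conditions: LiN(SiMe3)2 (1 equiv), THF, −78 °C; MeOCH2Li (from Bu3SnCH2OMe, n-BuLi, THF, −78 °C), −78 °C; AcOH quench; crude 20, Me3SiCHN2, PhMe/MeOH, 0 °C
Reagents that add atoms: (methoxymethyl)lithium, [Li]COC (made in the flask from tributyl(methoxymethyl)stannane, CCCC[Sn](CCCC)(CCCC)COC, and n-BuLi); trimethylsilyldiazomethane, C[Si](C)(C)C=[N+]=[N-]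
Why: with the side chain masked as its lithium carboxylate the lactone carbonyl is the only electrophile, so the small organolithium should add once to give a lithium hemiketal that is stable at −78 °C (organolithium mono-addition to a γ-lactone), and neutral diazoalkane esterification then restores the methyl ester; the hemiketal centre is lost later and needs no control.

Step 10
Reactants: 21 methyl (2S)-3-[(3R,4S,5R)-2-hydroxy-2-(methoxymethyl)-5-methyl-3-(prop-2-en-1-yl)-4-(3,4,5-trimethoxyphenyl)oxolan-3-yl]-2-methoxypropanoate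
Product: 23 (2R,3S,3aR,5S)-5,7-dimethoxy-2-methyl-3a-(prop-2-en-1-yl)-3-(3,4,5-trimethoxyphenyl)-3,3a,4,5-tetrahydro-1-benzofuran-6(2H)-one, via hydroxy diketone 22 (not isolated)
Conditions: KOtBu (2.2 equiv), THF, 0 °C to rt; then TsOH·H2O (excess over base), rt
Reagents that add atoms: none
Why: Dieckmann-type intramolecular Claisen condensation followed by acid-catalysed cyclodehydration: the ring-opened hydroxy ketone can enolise only at C7 because C3a is quaternary, the enolate should close the six-membered ring on the activated methyl ester to give the 2-methoxy-1,3-dione enolate as thermodynamic sink, and the C2 hydroxyl can then form an enol ether only with C7a (five-membered ring), while C5 stays alpha to nothing more acidic than an ester until ring B exists.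

Compound list
1 | (4R)-4-benzyl-1,3-oxazolidin-2-one | O=C1N[C@H](Cc2ccccc2)CO1 | starting material
2 | methoxyacetyl chloride | COCC(=O)Cl | starting material
3 | lithium salt of 1 (N-lithio oxazolidinone) | [Li+].O=C1[N-][C@H](Cc2ccccc2)CO1 | intermediate
4 | (4R)-4-benzyl-3-(methoxyacetyl)-1,3-oxazolidin-2-one | COCC(=O)N1[C@H](Cc2ccccc2)COC1=O | intermediate
5 | tert-butyl 2-(bromomethyl)prop-2-enoate | C=C(CBr)C(=O)OC(C)(C)C | starting material
6 | sodium (Z)-enolate of 4 | [Na+].CO/C=C(\[O-])N1[C@H](Cc2ccccc2)COC1=O | intermediate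
7 | tert-butyl (4S)-5-[(4R)-4-benzyl-2-oxo-1,3-oxazolidin-3-yl]-4-methoxy-2-methylidene-5-oxopentanoate | C=C(C[C@H](OC)C(=O)N1[C@H](Cc2ccccc2)COC1=O)C(=O)OC(C)(C)C | intermediate
8 | 5-tert-butyl 1-methyl (2S)-2-methoxy-4-methylidenepentanedioate | C=C(C[C@H](OC)C(=O)OC)C(=O)OC(C)(C)C | intermediate
9 | (4S)-4,5-dimethoxy-2-methylidene-5-oxopentanoic acid | C=C(C[C@H](OC)C(=O)OC)C(=O)O | intermediate
10 | (2R)-but-3-en-2-ol | C[C@@H](O)C=C | starting material
11 | 5-[(2R)-but-3-en-2-yl] 1-methyl (2S)-2-methoxy-4-methylidenepentanedioate | C=C(C[C@H](OC)C(=O)OC)C(=O)O[C@H](C)C=C | intermediate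
12 | methyl (2S)-2-methoxy-3-[(5R)-5-methyl-2-oxo-2,5-dihydrofuran-3-yl]propanoate | O=C1O[C@H](C)C=C1C[C@H](OC)C(=O)OC | intermediate
13 | 5-bromo-1,2,3-trimethoxybenzene | COc1cc(Br)cc(OC)c1OC | starting material
14 | allyl bromide (3-bromoprop-1-ene) | C=CCBr | starting material
15 | (3,4,5-trimethoxyphenyl)lithium | [Li]c1cc(OC)c(OC)c(OC)c1 | intermediate
16 | lithium bis(3,4,5-trimethoxyphenyl)cuprate | [Li+].COc1cc([Cu-]c2cc(OC)c(OC)c(OC)c2)cc(OC)c1OC | intermediate
17 | lithium (4S,5R)-3-[(2S)-2,3-dimethoxy-3-oxopropyl]-5-methyl-4-(3,4,5-trimethoxyphenyl)-4,5-dihydrofuran-2-olate | [Li+].COC(=O)[C@@H](OC)CC1=C([O-])O[C@H](C)[C@H]1c1cc(OC)c(OC)c(OC)c1 | intermediate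
18 | methyl (2S)-2-methoxy-3-[(3R,4S,5R)-5-methyl-2-oxo-3-(prop-2-en-1-yl)-4-(3,4,5-trimethoxyphenyl)oxolan-3-yl]propanoate | C=CC[C@]1(C[C@H](OC)C(=O)OC)C(=O)O[C@H](C)[C@H]1c1cc(OC)c(OC)c(OC)c1 | intermediate
19 | (2S)-2-methoxy-3-[(3R,4S,5R)-5-methyl-2-oxo-3-(prop-2-en-1-yl)-4-(3,4,5-trimethoxyphenyl)oxolan-3-yl]propanoic acid | C=CC[C@]1(C[C@H](OC)C(=O)O)C(=O)O[C@H](C)[C@H]1c1cc(OC)c(OC)c(OC)c1 | intermediate
20 | (2S)-3-[(3R,4S,5R)-2-hydroxy-2-(methoxymethyl)-5-methyl-3-(prop-2-en-1-yl)-4-(3,4,5-trimethoxyphenyl)oxolan-3-yl]-2-methoxypropanoic acid (anomers) | C=CC[C@]1(C[C@H](OC)C(=O)O)C(O)(COC)O[C@H](C)[C@H]1c1cc(OC)c(OC)c(OC)c1 | intermediate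
21 | methyl (2S)-3-[(3R,4S,5R)-2-hydroxy-2-(methoxymethyl)-5-methyl-3-(prop-2-en-1-yl)-4-(3,4,5-trimethoxyphenyl)oxolan-3-yl]-2-methoxypropanoate (anomers) | C=CC[C@]1(C[C@H](OC)C(=O)OC)C(O)(COC)O[C@H](C)[C@H]1c1cc(OC)c(OC)c(OC)c1 | intermediate
22 | (4R,6S)-4-[(1S,2R)-2-hydroxy-1-(3,4,5-trimethoxyphenyl)propyl]-2,6-dimethoxy-4-(prop-2-en-1-yl)cyclohexane-1,3-dione (C2 of the dione not defined; formed as its enolate) | C=CC[C@@]1(C[C@H](OC)C(=O)C(OC)C1=O)[C@H](c1cc(OC)c(OC)c(OC)c1)[C@@H](C)O | intermediate
23 | (2R,3S,3aR,5S)-5,7-dimethoxy-2-methyl-3a-(prop-2-en-1-yl)-3-(3,4,5-trimethoxyphenyl)-3,3a,4,5-tetrahydro-1-benzofuran-6(2H)-one | C=CC[C@]12C[C@H](OC)C(=O)C(OC)=C1O[C@H](C)[C@H]2c1cc(OC)c(OC)c(OC)c1 | target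

Total step count: 10
Longest linear sequence: 10 steps (1 to 23 through 4, 7, 8, 9, 11, 12, 18, 19 and 21)

Steps most likely to fail

Step 7. Conjugate addition to the α-substituted enoate may be slow, and C-allylation of the hindered, fully substituted enolate may be slow enough for proton transfer from C5 (loss of configuration or allylation at C5) or O-allylation to compete. The fallback sets out from 12: the cuprate addition is run in the presence of Me3SiCl, so that the enolate is trapped at once as the neutral silyl ketene acetal methyl (2S)-2-methoxy-3-[(4S,5R)-5-methyl-4-(3,4,5-trimethoxyphenyl)-2-(trimethylsilyloxy)-4,5-dihydrofuran-3-yl]propanoate F1. This is then allylated without base by allyl methyl carbonate with catalytic Pd2(dba)3 and dppe (zerovalent palladium, Tsuji allylation of a ketene silyl acetal), the π-allyl complex again being attacked on the face opposite the aryl group. The fallback comes back to the route at 18.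

Step 9. The organolithium may fail to add to the neopentyl lactone carbonyl, may add twice after ring opening, or may attack the carboxylate. The fallback sets out from 19 and reverses the roles of the two carbonyl groups. Amide coupling (EDC·HCl, HOBt, MeNHOMe·HCl, iPr2NEt) gives the Weinreb amide (2S)-N,2-dimethoxy-N-methyl-3-[(3R,4S,5R)-5-methyl-2-oxo-3-(prop-2-en-1-yl)-4-(3,4,5-trimethoxyphenyl)oxolan-3-yl]propanamide F2. MeOCH2Li should add to this unhindered, chelating acyl group in preference to the hindered lactone and give the methoxymethyl ketone (3R,4S,5R)-3-[(2S)-2,4-dimethoxy-3-oxobutyl]-5-methyl-3-(prop-2-en-1-yl)-4-(3,4,5-trimethoxyphenyl)oxolan-2-one F3. LiN(SiMe3)2 at −78 °C should then deprotonate the less hindered methoxymethyl carbon, and the C7 enolate attacks the lactone carbonyl with ring opening (intramolecular Claisen condensation). The fallback comes back to the route at 22, which is cyclodehydrated with acid as in step 10.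

Step 10. Ring closure may be slow or reversible, and prolonged exposure to alkoxide may erode C5. The fallback sets out from 18 and closes ring B by olefination instead of condensation. Two equivalents of Ph3P=CHOMe (from (methoxymethyl)triphenylphosphonium chloride and KN(SiMe3)2, THF, −78 to 0 °C) are acylated by the methyl ester to give the non-basic acyl-stabilised ylide (3R,4S,5R)-3-[(2S)-2,4-dimethoxy-3-oxo-4-(triphenyl-λ5-phosphanylidene)butyl]-5-methyl-3-(prop-2-en-1-yl)-4-(3,4,5-trimethoxyphenyl)oxolan-2-one F4. Heating in toluene should then effect intramolecular Wittig olefination of the lactone carbonyl. The fallback comes back to the route at 23.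

Further compounds
F1 | step 7 | methyl (2S)-2-methoxy-3-[(4S,5R)-5-methyl-4-(3,4,5-trimethoxyphenyl)-2-(trimethylsilyloxy)-4,5-dihydrofuran-3-yl]propanoate | COC(=O)[C@@H](OC)CC1=C(O[Si](C)(C)C)O[C@H](C)[C@H]1c1cc(OC)c(OC)c(OC)c1
F2 | step 9 | (2S)-N,2-dimethoxy-N-methyl-3-[(3R,4S,5R)-5-methyl-2-oxo-3-(prop-2-en-1-yl)-4-(3,4,5-trimethoxyphenyl)oxolan-3-yl]propanamide | C=CC[C@]1(C[C@H](OC)C(=O)N(C)OC)C(=O)O[C@H](C)[C@H]1c1cc(OC)c(OC)c(OC)c1
F3 | step 9 | (3R,4S,5R)-3-[(2S)-2,4-dimethoxy-3-oxobutyl]-5-methyl-3-(prop-2-en-1-yl)-4-(3,4,5-trimethoxyphenyl)oxolan-2-one | C=CC[C@]1(C[C@H](OC)C(=O)COC)C(=O)O[C@H](C)[C@H]1c1cc(OC)c(OC)c(OC)c1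
F4 | step 10 | (3R,4S,5R)-3-[(2S)-2,4-dimethoxy-3-oxo-4-(triphenyl-λ5-phosphanylidene)butyl]-5-methyl-3-(prop-2-en-1-yl)-4-(3,4,5-trimethoxyphenyl)oxolan-2-one | C=CC[C@]1(C[C@H](OC)C(=O)C(OC)=P(c2ccccc2)(c2ccccc2)c2ccccc2)C(=O)O[C@H](C)[C@H]1c1cc(OC)c(OC)c(OC)c1
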